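The earlier runs and the new flask are simulated from invented constants, noise included.

If Sunday's flask is run again, the stretch to watch is the one after 15.0 min, where its target read 39.6% and then 39.7%.

| setting | Sunday's | Thursday's | flask |
|---|---|---|---|
| substrate | 0.49 M | 0.98 M | 0.49 M |
| gas phase | 160 mM (held) | 160 mM (held) | 160 mM (held) |
| free catalyst | 1.1 mM | 1.1 mM | 1.1 mM |
| remark | the very flask that is asked about, followed so far | run made earlier |  |
| time |  |  | 40 min |

| run | time / min | target / % |
|---|---|---|
| Sunday's | 5.00 | 17.9 |
| Sunday's | 6.00 | 22.6 |
| Sunday's | 8.00 | 28.0 |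
| Sunday's | 10.0 | 32.2 |
| Sunday's | 12.0 | 36.2 |
| Sunday's | 15.0 | 39.6 |
| Sunday's | 20.0 | 39.7 |
| Thursday's | 5.00 | 13.1 |
| Thursday's | 6.00 | 17.5 |
| Thursday's | 8.00 | 22.3 |
| Thursday's | 12.0 | 26.8 |
| Thursday's | 15.0 | 28.9 |
| Thursday's | 20.0 | 30.8 |
| Thursday's | 30.0 | 24.5 |

(each reading ± 1 percentage point)

- time up to 40 min at which target stands highest
- the amount of target, in percent of the substrate charged, at that time

- at the start none of the gas phase is in solution

Two chemists read that flat pair differently. The first takes it as the top of Sunday's target, with Thursday's fall from 30.8% to 24.5% showing that target is consumed. The forecast is hers: 17.5 min and 40.8%, and of the flat pair it says “so the maximum lies between them”.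

The second works with the fraction left, not the fraction made. She assumes that dissolved gas and free catalyst hold steady, so substrate falls in a pseudo-first-order way and its fraction left is exp(−κt). Here κ, the fraction-left constant, is the logarithm of charged over left, per minute. She counts Sunday's target at 6.00 min as substrate gone and reads 0.0427 /min, and she expects κ to go with the free catalyst charged. For Sunday's flask this leaves 42.6% of the substrate at 20.0 min and 18.1% at 40 min. So she expects target to climb past 20.0 min, and she puts the flat pair down to a scatter of 1 percentage point.

The simulation gives 19.0 min and 40.0%, so the forecast stands and the top does not lie beyond 20.0 min.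

    substrate + dissolved gas + free catalyst → free catalyst + target (k = 9.20 /M²/s)
    free catalyst + target → spent catalyst (k = 0.00870 /M/s)
    target ⇌ isomer of the product (K = 4.20, k = 4.90 × 10⁻⁴ /s)
    gas phase ⇌ dissolved gas, rate k4*(csat - [dissolved gas]) (kL = 0.00740 /s)

The second view's number lies close early in this flask, though its steady dissolved gas is not what stands there. At 4.00 min, with free catalyst at 94.3% of its charge and dissolved gas at 0.0950 M on the way to 0.144 M at 18.9 min, exp(−κt) gives 84.3% of the substrate left, and the flask holds 85.4%. At 40.0 min it gives 18.1% against 36.4%, with free catalyst down to 3.93%. For the neighbour flask charged with 2.8 × 10⁻⁴ M of free catalyst, κ scales to 0.0109 /min, which gives 64.7% of the substrate left at 40.0 min. That flask holds 62.2% of its substrate.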